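## Retrosynthetic overview
- **Structural feature.** Ring A (C4a–C5–C6–C7–C8–C8a) is fully substituted. Oxygen sits on C5, C7 and C8a and carbon on C4a, C6 and C8, in unbroken alternation. This is the pattern of three alkoxyalkynes joined head to tail, and two of them are already linked by the O1–C2–C3–C4 chain of ring C.
- **Late stage.** The ring B quinone comes from its hydroquinone (Ag2O). C5–OH and the two ring B phenols come from ethyl and benzyl ethers (BCl3). C4=O comes from a silyl-protected carbinol.
- **Key disconnection.** C4a–C8a, C5–C6 and C7–C8 are cut together. This opens rings A and C at once to a (2S)-1,7-bis(ynol ether) and 1-methoxypropyne. Ring B is present from the first step, and rings A and C form in the same operation.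
- **Diyne.** It comes from 2,5-bis(benzyloxy)-4-methoxybenzaldehyde. C2 is set by asymmetric allylboration. O1–C8a is carried as a robust 1,2-dichlorovinyl ether and turned into the labile propynyl ether only in the last step before the cycloaddition. C4–C4a comes from lithium ethoxyacetylide and the aldehyde obtained by alkene cleavage.

Key step: step 10

Remarks on the chemistry:
- Flavanone numbering (O1, C2, C3, C4, C4a, C5–C8, C8a; ring B primed) is used for all intermediates.
- The C4 carbinol is carried as a mixture of epimers because C4 ends as a ketone.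
- 1-Methoxypropyne is assumed not to be reliably purchasable and is made in step 9.

## Route

Step 1
Reactants: 1 methoxyhydroquinone (2-methoxybenzene-1,4-diol)
Product: 2 1,4-bis(benzyloxy)-2-methoxybenzene
Conditions: BnBr (2.4 equiv), K2CO3, DMF, Ar, 20 → 50 °C
Reagents that add atoms: benzyl bromide, BrCc1ccccc1
Why: Williamson ether synthesis, in which both phenoxides are alkylated by the benzylic bromide and exclusion of air keeps the hydroquinone from oxidising.

Step 2
Reactants: 2 1,4-bis(benzyloxy)-2-methoxybenzene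
Product: 4 2,5-bis(benzyloxy)-4-methoxybenzaldehyde, via iminium chloride 3 (not isolated)
Conditions: POCl3, DMF, 0 → 60 °C; then H2O
Reagents that add atoms: N,N-dimethylformamide, CN(C)C=O; water, O
Why: Vilsmeier–Haack formylation, in which the chloroiminium ion attacks the only free ring carbon that is para to OMe and ortho to OBn (the way 1,2,4-trialkoxybenzenes give 2,4,5-trialkoxybenzaldehydes) and water hydrolyses iminium 3.

Step 3
Reactants: 4 2,5-bis(benzyloxy)-4-methoxybenzaldehyde
Product: 6 (1S)-1-[2,5-bis(benzyloxy)-4-methoxyphenyl]but-3-en-1-ol, via borinate ester 5 (not isolated)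
Conditions: (−)-Ipc2BOMe, allylMgBr, Et2O, 0 → 20 °C; 4, −78 °C; then NaOH, H2O2
Reagents that add atoms: allylmagnesium bromide, C=CC[Mg]Br
Why: Brown asymmetric allylboration through a closed chair transition state, in which the isopinocampheyl groups of the (+)-α-pinene series deliver allyl to the Si face of the formyl group (the sense known for benzaldehyde) and so set the (S) centre that becomes C2.

Step 4
Reactants: 6 (1S)-1-[2,5-bis(benzyloxy)-4-methoxyphenyl]but-3-en-1-ol; 7 trichloroethylene
Product: 9 1,4-bis(benzyloxy)-2-[(1S)-1-{[(E)-1,2-dichloroethenyl]oxy}but-3-en-1-yl]-5-methoxybenzene, via dichloroacetylene 8 (not isolated)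
Conditions: KH, THF, 0 °C; 7, −50 → 20 °C
Reagents that add atoms: none
Why: This is the trichloroethylene route to dichlorovinyl ethers: base eliminates HCl from 7 to give 8, the alkoxide of 6 adds anti to it to give the (E)-ether, and no bond at C2 is touched, so the configuration is kept.

Step 5
Reactants: 9 the (S)-dichlorovinyl homoallyl ether
Product: 11 (3S)-3-[2,5-bis(benzyloxy)-4-methoxyphenyl]-3-{[(E)-1,2-dichloroethenyl]oxy}propanal, via vicinal diol 10 (not isolated)
Conditions: OsO4 (2 mol %), NaIO4, 2,6-lutidine, dioxane–H2O, 20 °C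
Reagents that add atoms: osmium tetroxide, O=[Os](=O)(=O)=O; sodium periodate, [Na+].[O-]I(=O)(=O)=O
Why: Lemieux–Johnson cleavage, in which OsO4 should take the unhindered monosubstituted alkene ahead of the chlorine-deactivated trisubstituted enol ether, NaIO4 splits diol 10, and 2,6-lutidine keeps the medium near neutral.

Step 6
Reactants: 11 the (3S)-aldehyde; 12 ethoxyethyne
Product: 14 (1S)-1-[2,5-bis(benzyloxy)-4-methoxyphenyl]-1-{[(E)-1,2-dichloroethenyl]oxy}-5-ethoxypent-4-yn-3-ol (C4 epimers), via lithium ethoxyacetylide 13 (not isolated)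
Conditions: 12, n-BuLi, THF, −78 °C; then 11, −78 °C; H2O
Reagents that add atoms: none
Why: 1,2-Addition of a lithium acetylide to an aldehyde: at −78 °C carbonyl addition should outrun enolisation and β-elimination, the acetylide is too weak a base to attack the dichlorovinyl ether, and the new C4 centre is left uncontrolled because it is later oxidised.

Step 7
Reactants: 14 the ethoxyalkynyl carbinol
Product: 15 tert-butyldimethylsilyl ether of 14 (C4 epimers)
Conditions: TBSCl, imidazole, DMF, 0 → 20 °C
Reagents that add atoms: tert-butyldimethylsilyl chloride, CC(C)(C)[Si](C)(C)Cl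
Why: Standard silylation of a secondary alcohol, where the imidazole buffer avoids the acid-triggered Meyer–Schuster rearrangement of the ethoxyalkynyl carbinol.

Step 8
Reactants: 15 the silyl ether
Product: 18 1,4-bis(benzyloxy)-2-[(1S)-3-(tert-butyldimethylsilyloxy)-5-ethoxy-1-(prop-1-yn-1-yloxy)pent-4-yn-1-yl]-5-methoxybenzene (C4 epimers), via chloroethynyl ether 16 (not isolated), via lithioethynyl ether 17 (not isolated)
Conditions: n-BuLi (2.3 equiv), THF, −78 → −40 °C; MeI, HMPA, −78 → 20 °C; Et3N-deactivated silica, kept below 25 °C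
Reagents that add atoms: iodomethane, CI
Why: Second stage of the trichloroethylene route to alkynyl ethers (elimination of HCl to 16, chlorine–lithium exchange to 17, SN2 methylation), placed last so that the benzylic alkynyl ether, which is labile to acid, to a [3,3] shift near 60 °C and to retro-ene loss, meets no other reagent before the cycloaddition.

Step 9
Reactants: 19 chloroacetaldehyde dimethyl acetal (2-chloro-1,1-dimethoxyethane)
Product: 21 1-methoxyprop-1-yne, via sodium methoxyacetylide 20 (not isolated)
Conditions: NaNH2 (3.2 equiv), NH3(l), −33 °C; MeI; then H2O, distillation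
Reagents that add atoms: iodomethane, CI
Why: Loss of HCl and MeOH from an α-chloroacetal with NaNH2 gives the sodium alkoxyacetylide, which is alkylated in liquid ammonia; this is the standard preparation of 1-alkoxy-1-alkynes.

Step 10
Reactants: 18 the (S)-1,7-bis(ynol ether); 21 1-methoxyprop-1-yne
Product: 23 (2S)-2-[2,5-bis(benzyloxy)-4-methoxyphenyl]-4-(tert-butyldimethylsilyloxy)-5-ethoxy-7-methoxy-6,8-dimethylchroman (C4 epimers), via rhodacyclopentadiene 22 (not isolated)
Conditions: RhCl(PPh3)3 (10 mol %), 21 (5 equiv), 4 Å MS, toluene, 20 → 40 °C, slow addition of 18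
Reagents that add atoms: none
Why: Proposed new method: loss of PPh3 lets univalent rhodium bind both alkynes of 18, and oxidative coupling gives rhodacyclopentadiene 22 of trivalent rhodium, in which C4a–C8a is made and ring C is closed as the six-membered ring O1–C2–C3–C4–C4a–C8a fused to the metallacycle, the only junction the tether allows. Insertion of 21 into a Rh–C bond and reductive elimination then make C5–C6 and C7–C8 and close ring A as a six-membered carbocycle in the (2+2+2) mode. The closest known reaction type is the RhCl(PPh3)3-catalysed cycloaddition near room temperature of 1,6- and 1,7-diynes bearing one ynamide or alkynyl ether terminus with a free alkoxyalkyne, whereas three internal ynol ethers giving a hexasubstituted arene have not been shown. No stereocentre is formed, since C2 is a spectator and C4 stays an epimer mixture. The selectivity needed is the orientation of 21 (its methyl-bearing carbon to C5, its methoxy-bearing carbon to C8), and it rests on polarity matching, because metal-bound C5 is the electron-poor oxygen-bearing carbon of its ynol ether and C8 the electron-rich β-carbon of the other, so the donor carbon of 21 meets C5 and its acceptor carbon meets C8, with little steric bias as OEt and Me are of like size. Homotrimerisation of 21 and dimerisation of 18 are countered by feeding 18 slowly into excess 21, and the temperature limit keeps the [3,3] shift and retro-ene loss of the benzylic alkynyl ether from competing.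

Step 11
Reactants: 23 the 4-silyloxychroman
Product: 24 (2S)-2-[2,5-bis(benzyloxy)-4-methoxyphenyl]-5-ethoxy-7-methoxy-6,8-dimethylchroman-4-ol (C4 epimers)
Conditions: Bu4NF, THF, 0 → 20 °C
Reagents that add atoms: none
Why: Fluoride-driven cleavage of the Si–O bond; as no carbonyl group is present yet, the basic fluoride cannot open ring C or disturb C2.

Step 12
Reactants: 24 the flavan-4-ol
Product: 25 (2S)-2-[2,5-bis(benzyloxy)-4-methoxyphenyl]-5-ethoxy-7-methoxy-6,8-dimethylchroman-4-one
Conditions: Dess–Martin periodinane, NaHCO3, CH2Cl2, 0 → 20 °C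
Reagents that add atoms: none
Why: Dess–Martin oxidation of a secondary benzylic alcohol, where the bicarbonate buffer avoids ionisation at C4 and the near-neutral medium avoids retro-oxa-Michael opening, so both C4 epimers converge on one ketone with C2 intact.

Step 13
Reactants: 25 the protected flavanone
Product: 26 (2S)-2-(2,5-dihydroxy-4-methoxyphenyl)-5-hydroxy-7-methoxy-6,8-dimethylchroman-4-one
Conditions: BCl3 (6 equiv), C6HMe5 (6 equiv), CH2Cl2, −78 → 0 °C; then H2O
Reagents that add atoms: none
Why: Lewis-acid ether cleavage, in which BCl3 removes aryl benzyl ethers at low temperature with pentamethylbenzene as a non-basic benzyl cation trap, and chelation between C4=O and the C5 oxygen directs chloride to the ethyl group, while the unchelated methyl ethers at C7 and C4' should react more slowly.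

Step 14
Reactants: 26 the hydroquinone
Product: 27 target, 2-[(2S)-5-hydroxy-7-methoxy-6,8-dimethyl-4-oxochroman-2-yl]-5-methoxycyclohexa-2,5-diene-1,4-dione
Conditions: Ag2O, Na2SO4, CH2Cl2–Et2O, 20 °C, dark
Reagents that add atoms: none
Why: Two-electron oxidation of a p-hydroquinone to the p-benzoquinone by Ag2O under neutral anhydrous conditions; the chelated C5 phenol has no para oxygen and should stay, and nothing acidic or basic reaches C2.

## Compound list
1 | methoxyhydroquinone | COc1cc(O)ccc1O | starting material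
2 | 1,4-bis(benzyloxy)-2-methoxybenzene | COc1cc(OCc2ccccc2)ccc1OCc1ccccc1 | intermediate
3 | [2,5-bis(benzyloxy)-4-methoxybenzylidene]dimethyliminium chloride | COc1cc(OCc2ccccc2)c(C=[N+](C)C)cc1OCc1ccccc1.[Cl-] | intermediate
4 | 2,5-bis(benzyloxy)-4-methoxybenzaldehyde | COc1cc(OCc2ccccc2)c(C=O)cc1OCc1ccccc1 | intermediate
5 | (S)-1-arylbut-3-enyl bis(isopinocampheyl)borinate | COc1cc(OCc2ccccc2)c(cc1OCc1ccccc1)[C@@H](OB([C@@H]3C[C@@H]4C[C@H]([C@H]3C)C4(C)C)[C@@H]3C[C@@H]4C[C@H]([C@H]3C)C4(C)C)CC=C | intermediate
6 | (1S)-1-[2,5-bis(benzyloxy)-4-methoxyphenyl]but-3-en-1-ol | COc1cc(OCc2ccccc2)c(cc1OCc1ccccc1)[C@@H](O)CC=C | intermediate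
7 | trichloroethylene | ClC=C(Cl)Cl | starting material
8 | dichloroacetylene | ClC#CCl | intermediate
9 | (S)-homoallyl (E)-1,2-dichlorovinyl ether | COc1cc(OCc2ccccc2)c(cc1OCc1ccccc1)[C@@H](O/C(Cl)=C\Cl)CC=C | intermediate
10 | (4S)-4-aryl-4-[(E)-1,2-dichlorovinyloxy]butane-1,2-diol (diol carbon epimers) | COc1cc(OCc2ccccc2)c(cc1OCc1ccccc1)[C@@H](O/C(Cl)=C\Cl)CC(O)CO | intermediate
11 | (3S)-3-aryl-3-[(E)-1,2-dichlorovinyloxy]propanal | COc1cc(OCc2ccccc2)c(cc1OCc1ccccc1)[C@@H](O/C(Cl)=C\Cl)CC=O | intermediate
12 | ethoxyethyne | C#COCC | starting material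
13 | lithium ethoxyacetylide | [Li]C#COCC | intermediate
14 | (1S)-1-aryl-1-[(E)-1,2-dichlorovinyloxy]-5-ethoxypent-4-yn-3-ol (C4 epimers) | COc1cc(OCc2ccccc2)c(cc1OCc1ccccc1)[C@@H](O/C(Cl)=C\Cl)CC(O)C#COCC | intermediate
15 | TBS ether of 14 (C4 epimers) | COc1cc(OCc2ccccc2)c(cc1OCc1ccccc1)[C@@H](O/C(Cl)=C\Cl)CC(O[Si](C)(C)C(C)(C)C)C#COCC | intermediate
16 | chloroethynyl ether | COc1cc(OCc2ccccc2)c(cc1OCc1ccccc1)[C@@H](OC#CCl)CC(O[Si](C)(C)C(C)(C)C)C#COCC | intermediate
17 | lithioethynyl ether | COc1cc(OCc2ccccc2)c(cc1OCc1ccccc1)[C@@H](OC#C[Li])CC(O[Si](C)(C)C(C)(C)C)C#COCC | intermediate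
18 | (S)-1,7-diyne: propynyl ether at C2, ethoxyalkynyl carbinol TBS ether at C4 (C4 epimers) | COc1cc(OCc2ccccc2)c(cc1OCc1ccccc1)[C@@H](OC#CC)CC(O[Si](C)(C)C(C)(C)C)C#COCC | intermediate
19 | chloroacetaldehyde dimethyl acetal | COC(CCl)OC | starting material
20 | sodium methoxyacetylide | [Na]C#COC | intermediate
21 | 1-methoxyprop-1-yne | CC#COC | intermediate
22 | chlorobis(triphenylphosphine)rhodacyclopentadiene fused to ring C (Rh on C5 and C8) | CCOC1=C2C(O[Si](C)(C)C(C)(C)C)C[C@@H](c3cc(OCc4ccccc4)c(OC)cc3OCc3ccccc3)OC2=C(C)[Rh-2]1(Cl)([P+](c1ccccc1)(c1ccccc1)c1ccccc1)[P+](c1ccccc1)(c1ccccc1)c1ccccc1 | intermediate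
23 | (2S)-2-[2,5-bis(benzyloxy)-4-methoxyphenyl]-4-(tert-butyldimethylsilyloxy)-5-ethoxy-7-methoxy-6,8-dimethylchroman (C4 epimers) | COc1cc(OCc2ccccc2)c(cc1OCc1ccccc1)[C@@H]3CC(O[Si](C)(C)C(C)(C)C)c4c(OCC)c(C)c(OC)c(C)c4O3 | intermediate
24 | (2S)-flavan-4-ol (C4 epimers) | COc1cc(OCc2ccccc2)c(cc1OCc1ccccc1)[C@@H]3CC(O)c4c(OCC)c(C)c(OC)c(C)c4O3 | intermediate
25 | (2S)-2-[2,5-bis(benzyloxy)-4-methoxyphenyl]-5-ethoxy-7-methoxy-6,8-dimethylchroman-4-one | COc1cc(OCc2ccccc2)c(cc1OCc1ccccc1)[C@@H]3CC(=O)c4c(OCC)c(C)c(OC)c(C)c4O3 | intermediate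
26 | (2S)-2-(2,5-dihydroxy-4-methoxyphenyl)-5-hydroxy-7-methoxy-6,8-dimethylchroman-4-one | COc1cc(O)c(cc1O)[C@@H]2CC(=O)c3c(O)c(C)c(OC)c(C)c3O2 | intermediate
27 | CNP0208927.1 | COC1=CC(=O)C([C@@H]2CC(=O)c3c(O)c(C)c(OC)c(C)c3O2)=CC1=O | target

## Step count
Total step count: 14.
Longest linear sequence: 13 steps (steps 1–8 and 10–14). Step 9 is a one-step side branch.

## Steps most likely to fail

**Step 10.**
- *What may go wrong.* Oxidative coupling of two fully substituted, electron-rich alkynes on rhodium may be slower than homotrimerisation of 21. Compound 21 may insert in the reverse sense. The benzylic alkynyl ether may rearrange before it is consumed.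
- *Fallback.* The fallback gives up the cycloaddition and builds the flavanone by known chalcone chemistry. It sets out from aldehyde 4 and comes back at flavanone 25.
- Commercial 2,4,6-trihydroxyacetophenone is C-methylated twice (MeI, NaOMe, MeOH) to 2,4,6-trihydroxy-3,5-dimethylacetophenone F1.
- The unchelated para hydroxyl is methylated (Me2SO4, one equivalent, K2CO3, acetone) to 2,6-dihydroxy-4-methoxy-3,5-dimethylacetophenone F2.
- One of the two equivalent chelated hydroxyls is ethylated (EtI, K2CO3, DMF) to 2-ethoxy-6-hydroxy-4-methoxy-3,5-dimethylacetophenone F3.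
- Claisen–Schmidt condensation of F3 with 4 (KOH, EtOH) should give the (E)-2'-hydroxychalcone F4.
- Oxa-Michael ring closure (NaOAc, EtOH, reflux) should then give the racemic flavanone F5.
- Kinetic resolution by asymmetric transfer hydrogenation (Cp*RhCl[(R,R)-TsDPEN], HCO2H–Et3N, EtOAc) is a method known for flavanones. It should reduce the (2R)-ketone to the cis-(2R,4R)-flavan-4-ol F6 and leave the (2S)-ketone 25, which is separated by chromatography.

**Step 13.**
- *What may go wrong.* The twisted, doubly flanked C7 methyl ether may be lost, or the C4' methyl ether next to a newly formed boron phenolate. The Lewis acid may cause heterolysis of O1–C2, which is benzylic to the donor-rich ring B, with erosion of the configuration. The electron-rich rings may be C-benzylated.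
- *Fallback.* The fallback separates the two kinds of ether cleavage and keeps strong Lewis acid away. It sets out from 25 and comes back at 26.
- MgI2·OEt2 (Et2O–toluene, gentle warming) is a weak chelating Lewis acid known to dealkylate only the ether next to a carbonyl group. It should give (2S)-2-[2,5-bis(benzyloxy)-4-methoxyphenyl]-5-hydroxy-7-methoxy-6,8-dimethylchroman-4-one F7.
- Neutral hydrogenolysis (H2, Pd/C, EtOAc) then removes both benzyl groups to give 26.

**Step 8.**
- *What may go wrong.* C-methylation of acetylide 17 needs a polar cosolvent and warming. During that time excess base may metalate the propargylic C4–H or the benzyl ethers, and the benzylic alkynyl ether may rearrange or be hydrated on work-up.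
- *Fallback.* The C8 methyl group is brought in after ring A exists. The fallback sets out from 15 and comes back at 23.
- Acetylide 17, made as in step 8, is quenched cold with water to give the terminal ethynyl ether F8.
- F8 is cycloadded with 21 under the conditions of step 10 to the 8-unsubstituted chroman F9. This relies on the same unproven reaction type as step 10, but with a less hindered terminal alkyne.
- The single free position of ring A is flanked by O1 and OMe and para to OEt. It is brominated (NBS, MeCN, 0 °C) to the 8-bromochroman F10.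
- Suzuki–Miyaura methylation (MeB(OH)2, Pd(OAc)2, SPhos, K3PO4, toluene–H2O, 90 °C) then gives 23.

## Further compounds
F1 | step 10 | 1-(2,4,6-trihydroxy-3,5-dimethylphenyl)ethanone | CC(=O)c1c(O)c(C)c(O)c(C)c1O
F2 | step 10 | 1-(2,6-dihydroxy-4-methoxy-3,5-dimethylphenyl)ethanone | CC(=O)c1c(O)c(C)c(OC)c(C)c1O
F3 | step 10 | 1-(2-ethoxy-6-hydroxy-4-methoxy-3,5-dimethylphenyl)ethanone | CCOc1c(C)c(OC)c(C)c(O)c1C(C)=O
F4 | step 10 | (E)-3-[2,5-bis(benzyloxy)-4-methoxyphenyl]-1-(2-ethoxy-6-hydroxy-4-methoxy-3,5-dimethylphenyl)prop-2-en-1-one | CCOc1c(C)c(OC)c(C)c(O)c1C(=O)/C=C/c1cc(OCc2ccccc2)c(OC)cc1OCc1ccccc1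
F5 | step 10 | racemic 2-[2,5-bis(benzyloxy)-4-methoxyphenyl]-5-ethoxy-7-methoxy-6,8-dimethylchroman-4-one | COc1cc(OCc2ccccc2)c(cc1OCc1ccccc1)C3CC(=O)c4c(OCC)c(C)c(OC)c(C)c4O3
F6 | step 10 | (2R,4R)-2-[2,5-bis(benzyloxy)-4-methoxyphenyl]-5-ethoxy-7-methoxy-6,8-dimethylchroman-4-ol | COc1cc(OCc2ccccc2)c(cc1OCc1ccccc1)[C@H]3C[C@@H](O)c4c(OCC)c(C)c(OC)c(C)c4O3
F7 | step 13 | (2S)-2-[2,5-bis(benzyloxy)-4-methoxyphenyl]-5-hydroxy-7-methoxy-6,8-dimethylchroman-4-one | COc1cc(OCc2ccccc2)c(cc1OCc1ccccc1)[C@@H]3CC(=O)c4c(O)c(C)c(OC)c(C)c4O3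
F8 | step 8 | (S)-1,7-diyne with a terminal ethynyl ether at C2 (C4 epimers) | COc1cc(OCc2ccccc2)c(cc1OCc1ccccc1)[C@@H](OC#C)CC(O[Si](C)(C)C(C)(C)C)C#COCC
F9 | step 8 | (2S)-2-[2,5-bis(benzyloxy)-4-methoxyphenyl]-4-(tert-butyldimethylsilyloxy)-5-ethoxy-7-methoxy-6-methylchroman (C4 epimers) | COc1cc(OCc2ccccc2)c(cc1OCc1ccccc1)[C@@H]3CC(O[Si](C)(C)C(C)(C)C)c4c(OCC)c(C)c(OC)cc4O3
F10 | step 8 | 8-bromo derivative of F9 (C4 epimers) | COc1cc(OCc2ccccc2)c(cc1OCc1ccccc1)[C@@H]3CC(O[Si](C)(C)C(C)(C)C)c4c(OCC)c(C)c(OC)c(Br)c4O3
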